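The rate constants were set for the occasion; the result is computed.

**Reagent leftover.** The leftover I ask about first is reagent. A substrate that goes the whole way to triple product takes 3 reagent, so full conversion would leave 0.210 M of it in autumn and 0.0600 M in dusk. In summer it would need 0.750 M against the 0.300 M charged, so reagent is there the limiting reagent.

| setting | autumn | dusk | summer |
|---|---|---|---|
| substrate | 0.030 M | 0.080 M | 0.25 M |
| reagent | 0.300 M | 0.300 M | 0.300 M |
| time | 50 min | 50 min | 50 min |

    substrate + reagent → mono adduct (k1 = 0.0031 /M/s)
    reagent + mono adduct → double product (k2 = 0.0038 /M/s)
    reagent + double product → triple product (k3 = 0.0034 /M/s)
    substrate + triple product ⇌ idle adduct, settled at all times (K4 = 1.4 /M)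

- [triple product] (only what is free in solution) at the end for autumn, dusk, summer, in this order
- the course of these numbers from the first flask to the last (rises all the way / hardly changes / falls, then rises / rises, then falls / falls all the way)

- in percentages every species weighs as the substrate in it: one idle adduct counts as two
- for triple product the idle adduct is counted in
- in an amount of triple product, one idle adduct counts as one triple product
- the concentration of triple product that is asked is that of its free form alone
- "hardly changes" means that all values lie within two and a half points (for a concentration: within two and a half percent of the largest)
- run time (autumn): 50 min

**Run time.** With reagent as charged, each addition is pseudo-first-order, with a lifetime between 14.6 min and 17.9 min. These lifetimes add up to 48.9 min, the chain time: the mean time a substrate needs to reach triple product. Since the lifetimes are close, I treat additions as random events, so the mean count per substrate is 3 times the run time over the chain time. The share with at least 3 additions then follows from Poisson counting. I assume about two additions per substrate by the end, which lowers the mean reagent by one substrate charge and stretches the chain time. For autumn that gives 54.3 min, a count of 2.76 and 0.0156 M of triple product. Binding is slight there, with 0.042 as the balance constant times starting substrate.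

**Substrate charge.** For dusk, with more substrate on the same reagent charge, the chain stretches to 66.7 min, which gives a count of 2.25 and 0.0313 M of triple product. In summer the reagent charge allows a count of 1.20, less than the clock offers, so I use that count. On that count I reckon 0.0753 M of substrate remaining in summer, which holds part of the triple product as idle adduct, and a free value of 0.0273 M. My row therefore runs rises, then falls: its summer value lies below its dusk value.

**Forecast and flask.** The forecast gives 0.0145 M, 0.028 M and 0.024 M, rises, then falls, on the ground that “at 0.25 M the reagent is nearly exhausted”, and its last value lies below mine. The flasks give 0.0151 M, 0.0291 M and 0.0252 M: rises, then falls.

**Chain read back.** In autumn the stretched chain time of 54.3 min is longer than the run of 50 min, and triple product stands at 50.4% of the substrate charged, with mono adduct made at 0.435 of the rate it is used up. In dusk the stretched chain time of 66.7 min exceeds the run by more, triple product stands at 36.9% at the end of the run, and after 500 min it has reached 99.3%.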